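## The problem

The target 18 is an achiral tetrameric phlorotannin: four benzene rings (ring A, 2,4,6-trihydroxyphenyl; ring B, the pentaoxygenated core; rings C and D, two 3,4,5-trihydroxyphenyl units) joined only through three diaryl ether oxygens, with eleven free phenolic hydroxyls. There is no stereocentre, so nothing has to be set or relayed; the difficulty lies in placing the oxygens and making the ether links. Ring B carries oxygen on five of its six carbons (aryloxy on B1, B4 and B6, hydroxyl on B3 and B5, hydrogen only on B2), and the oxygens on B4 and B6 are each flanked on both sides by further oxygen substituents, the worst case for metal-mediated C–O coupling. The free polyphenol, above all the pyrogallol-type rings C and D, is oxidised easily in air under basic conditions and is C-alkylated by carbocations, so all hydroxyls must stay masked by groups that tolerate organolithium reagents and heat and then fall in one acidic, non-oxidising operation. Because ring A is the most electron-rich ring of every intermediate (its C3 and C5 lie between two oxygens), late electrophilic substitution or lithiation cannot be directed to ring B; each oxygen must be in place before the rings are joined or must come from a ring-forming step. The enabling feature is the pattern of rings C and D: ether oxygen on C1, hydrogen on C2 and C6, hydroxyl on C3, C4 and C5. This is what results when the two carbons of an aryloxyalkyne (future C1 and C2) are inserted between the carbonyl carbon (future C3) and the vinylic α-carbon (future C6) of a 3,4-dialkoxycyclobutenone, so both rings can be grown on oxygens that ring B already carries.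

## Retrosynthesis

**Target 18 to protected tetramer 17.** Seven O–methyl and two O–ethyl bonds are cut. Simple alkyl ethers are preferred to benzyl ethers because every building block is then commercial in the required form, and a Lewis-acid dealkylation releases only small alkyl bromides that do not alkylate the electron-rich rings, which a benzylic cation would. Compound 17 is shelf-stable and differs from 18 only in these nine groups; its two free hydroxyls are those created in the ring-forming step and need no protection. The forward reaction must cleave all nine ethers without touching the three diaryl ether bonds, which have no sp3 carbon for a nucleophile to attack.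

**Tetramer 17 to bis(ethynyl ether) 11 and cyclobutenone 15 (key disconnection).** In each of rings C and D the C1–C6 and C2–C3 bonds are cut, which takes both rings apart into an alkyne (C1, C2) and a four-carbon unit (C3–C6). The neighbouring cuts, through the B4–O/B6–O or O–C1 bonds, would require aryl–oxygen coupling at oxygens flanked on both sides. Here these C–O bonds already exist in 11 as ynol ether bonds, made from a phenol and a two-carbon electrophile. The precursor contains only rings A and B, and 15 is a seven-carbon compound used twice. The forward benzannulation must run twice on one molecule, the ketene–alkyne [2+2] step must have the correct regiochemistry, and the terminal aryl ethynyl ethers must survive 80–110 °C long enough to be captured.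

**Cyclobutenone 15 to methoxyacetyl chloride 12 and ethoxyacetylene 13.** The C1–C2 and C3–C4 bonds of the four-membered ring are cut, a ketene–ynol ether [2+2] cycloaddition through methoxyketene 14. No other cut of 15 leads to two commercial compounds in one step. The forward reaction requires that the alkoxyketene is trapped by the ynol ether faster than it oligomerises, and that the ketene carbonyl carbon bonds to the unsubstituted alkyne carbon; this puts OEt on C3 and OMe on C4, the positions that become C5 and C4 of rings C and D.

**Bis(ethynyl ether) 11 to bis(dichlorovinyl ether) 9, then to bisphenol 6 and trichloroethylene 7.** The two O–C(sp) bonds are cut. A phenol cannot be alkynylated directly, so each alkyne is carried as a 1,2-dichlorovinyl ether, formed by addition of the phenoxide to dichloroacetylene 8 released from 7 by base, and unmasked with an alkyllithium through the dilithium bis(acetylide) 10. Two molecules of 7 are needed, one for each hydroxyl of 6. Compound 6 has all five oxygens of ring B and the complete ring A. The forward steps require that two hindered phenoxides add, and that the elimination is faster than ring lithiation.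

**Bisphenol 6 to dialdehyde 4, then to fluoro dialdehyde 2 and phenol 3, then to aldehyde 1.** The two hydroxyls of 6 are traced back to formyl groups (aryl–C to aryl–O by Baeyer–Villiger oxidation through bis(formate) 5), and the ring A ether bond to an SNAr displacement of fluoride. The same two formyl groups, one ortho and one para to fluorine, activate that displacement, so the hindered phenol 3 is joined without a metal. The alternative of adding the second oxygen after the ether is made is rejected because electrophiles and bases would attack ring A. The second formyl group is therefore introduced on 1, where C3 and C5 are equivalent and no regiochemical question arises. Compounds 1 and 3 are commercial.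

## Roads not taken

Alternative 1: Ring A is cut at A2–A3 and A5–A6. In the forward sense dimethyl 3-oxoglutarate A2 would condense twice, under alkoxide base, with the aryloxymalonate A3 to give the phloroglucinol diester A1.
- Merits. The three ring A hydroxyls are formed free, so three fewer ethers need cleaving at the end, and A2 is a cheap bulk chemical.
- Weak points. A3 already contains rings B, C and D with both hindered ether links, so the step builds the one ring that is available commercially as 3 and leaves the real problem untouched. The malonate C–H of A3 is the most acidic site in the flask; once it is deprotonated the ester carbonyls are poor electrophiles, and a double Claisen condensation on a malonate enolate is mechanistically unfavourable. A1 then needs ester hydrolysis and double decarboxylation in addition to demethylation.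
- Comparison. The chosen plan also builds rings de novo, but it builds the two whose ether bonds are hard to make. Against the cheap reagents and free ring A hydroxyls of this road it sets the fact that its ring construction removes the hindered couplings instead of presupposing them.

Alternative 2: The B4–O and B6–O bonds are cut. Two equivalents of 3,4,5-trimethoxyphenol A6 would displace both fluorides of the difluoro dialdehyde A5 to give the tetraaryl dialdehyde A4, whose formyl groups are later converted into the B3 and B5 hydroxyls.
- Merits. Every reaction type is known. The nucleophile A6 is commercial and has no ortho substituents. The B4 fluoride is activated by two ortho formyl groups and the B6 fluoride by one ortho and one para. From A5 only three operations remain (double SNAr, double Baeyer–Villiger oxidation, global demethylation). In precedent and robustness of the key step this road is stronger than the chosen one.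
- Weak points. They lie in A5. Its ring A ether at B1 is meta to both formyl groups and cannot be made by SNAr; it needs a copper-mediated coupling of the doubly ortho-substituted phenol 3 next to a fluorine. The two formyl groups must then be introduced one after the other by directed lithiation, with aldehyde protection in between.
- Comparison. The chosen plan makes the A–O–B bond by an SNAr that the latent hydroxyls themselves activate, reaches the ring A–ring B bisphenol 6 in three steps from commercial material, and makes no aryl–oxygen bond at B4 or B6. The price is an untested annulation.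

Alternative 3: Ring B is cut at B6–B1 and B4–B3. The enolate of the bis(aryloxy)acetone A8 would add to the aryloxypropiolate A9 (Michael addition), the second α-carbon would acylate on the ester (Claisen), and tautomerisation would give the resorcinol A7 with all three ethers in place.
- Merits. It is the most convergent of the four plans. A8 comes from double O-alkylation of A6, no diaryl ether coupling is needed, and only the global demethylation follows A7. On step count it is shorter than the chosen route.
- Weak points. The β-carbon of A9 carries a donor oxygen, which lowers its electrophilicity. The adduct is a β-aryloxy acrylate that can expel the ring A phenoxide by addition–elimination. The enolate of A8 has an aryloxy leaving group on the α′-carbon and may enter Favorskii-type pathways. A9 is itself an aryl ynol ether derivative and requires the same acetylide chemistry as the chosen route.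
- Comparison. No close precedent exists for either bond-forming event with oxygen on all reacting carbons. Against the higher convergence the chosen plan sets a key step with a close known counterpart (alkoxyalkynes in the same annulation) and regiocontrol inherent in a pericyclic sequence.

Key step: step 7

Remark on the chemistry: 3 and 13 (the latter as its hexane solution) are taken as commercial; the (E) geometry of 9 and the (Z) geometry drawn for 16 are mechanistic expectations without consequence, since both elements are destroyed in the next bond reorganisation.

## Route

Step 1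
Reactants: 1 4-fluoro-2,6-dimethoxybenzaldehyde
Product: 2 4-fluoro-2,6-dimethoxybenzene-1,3-dicarbaldehyde
Conditions: Cl2CHOMe, TiCl4, CH2Cl2, 0 °C → rt; then ice/H2O
Reagents that add atoms: dichloromethyl methyl ether, COC(Cl)Cl; water, O
Why: Rieche formylation; C3 (equivalent to C5) is ortho and para to the two methoxy groups and meta to the existing formyl group, so the chloro(methoxy)methyl cation should attack there, and aqueous work-up hydrolyses the α-chloro ether to the aldehyde.

Step 2
Reactants: 2 4-fluoro-2,6-dimethoxybenzene-1,3-dicarbaldehyde; 3 2,4,6-trimethoxyphenol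
Product: 4 2,6-dimethoxy-4-(2,4,6-trimethoxyphenoxy)benzene-1,3-dicarbaldehyde
Conditions: K2CO3, DMF, rt → 50 °C, Ar
Reagents that add atoms: none
Why: SNAr; the fluoride of 2 has one ortho and one para formyl group, so the hindered but strongly nucleophilic phenoxide of 3 should add and expel fluoride under mild carbonate conditions, while the methoxy groups are far poorer leaving groups.

Step 3
Reactants: 4 2,6-dimethoxy-4-(2,4,6-trimethoxyphenoxy)benzene-1,3-dicarbaldehyde
Product: 6 2,6-dimethoxy-4-(2,4,6-trimethoxyphenoxy)benzene-1,3-diol, via bis(formate) 5 (not isolated)
Conditions: mCPBA (2.5 equiv), CH2Cl2, 0 °C → rt; aq. NaHCO3 wash; then K2CO3 (cat.), MeOH, rt, Ar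
Reagents that add atoms: mCPBA (3-chloroperoxybenzoic acid), OOC(=O)c1cccc(Cl)c1
Why: Double Baeyer–Villiger (Dakin-type) oxidation; each formyl group sits on an aryl carbon flanked by two oxygen substituents, so aryl migration in the Criegee intermediate is strongly preferred over hydride migration, and catalytic carbonate in methanol then transfers the formyl groups to the solvent.

Step 4
Reactants: 6 2,6-dimethoxy-4-(2,4,6-trimethoxyphenoxy)benzene-1,3-diol; 7 trichloroethylene
Product: 9 1,3-bis{[(E)-1,2-dichloroethenyl]oxy}-2,6-dimethoxy-4-(2,4,6-trimethoxyphenoxy)benzene, via dichloroacetylene 8 (not isolated)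
Conditions: 7 (3 equiv), K2CO3 (4 equiv), DMF, 70 °C, Ar
Reagents that add atoms: trichloroethylene (second equivalent of 7), ClC=C(Cl)Cl
Why: Base-mediated vinylation of phenols with trichloroethylene, the standard entry to aryl 1,2-dichlorovinyl ethers: K2CO3 dehydrochlorinates 7 to dichloroacetylene 8, and each of the two phenoxides of 6 adds to one molecule of 8 in anti fashion and is protonated to the (E)-dichlorovinyl ether, so two equivalents of 7 are consumed. The slim linear electrophile should tolerate the flanked oxygens.

Step 5
Reactants: 9 1,3-bis{[(E)-1,2-dichloroethenyl]oxy}-2,6-dimethoxy-4-(2,4,6-trimethoxyphenoxy)benzene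
Product: 11 1,3-bis(ethynyloxy)-2,6-dimethoxy-4-(2,4,6-trimethoxyphenoxy)benzene, via dilithium bis(acetylide) 10 (not isolated)
Conditions: n-BuLi (4.4 equiv), THF, −78 → −40 °C; then H2O, −78 → 0 °C; used at once
Reagents that add atoms: none
Why: Dehydrochlorination of each dichlorovinyl ether to the chloroalkynyl ether followed by lithium–chlorine exchange gives the lithium aryloxyacetylide, the established route to ynol ethers with two equivalents of alkyllithium per vinyl ether; cold protonation frees the terminal alkynes, and at −78 °C ring lithiation should not compete.

Step 6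
Reactants: 12 methoxyacetyl chloride; 13 ethoxyacetylene
Product: 15 racemic 3-ethoxy-4-methoxycyclobut-2-en-1-one, via methoxyketene 14 (not isolated)
Conditions: Et3N, Et2O, 0 °C → rt, slow addition of 12 to 13 (2 equiv) and Et3N
Reagents that add atoms: none
Why: Dehydrochlorination gives methoxyketene, which is trapped in a ketene–ynol ether [2+2] cycloaddition by the alkyne present in excess; the nucleophilic terminal carbon of 13 bonds to the ketene carbonyl carbon, placing OEt on C3 and OMe on C4 (one stereocentre, formed racemic and destroyed in step 7).

Step 7
Reactants: 11 1,3-bis(ethynyloxy)-2,6-dimethoxy-4-(2,4,6-trimethoxyphenoxy)benzene; 15 racemic 3-ethoxy-4-methoxycyclobut-2-en-1-one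
Product: 17 5,5'-{[2,4-dimethoxy-6-(2,4,6-trimethoxyphenoxy)-1,3-phenylene]bis(oxy)}bis(3-ethoxy-2-methoxyphenol), via vinylketene 16 (not isolated)
Conditions: 15 (3 equiv), PhMe (0.1 M, degassed), 80 °C then 110 °C, sealed tube, Ar; then K2CO3, MeOH, rt
Reagents that add atoms: 3-ethoxy-4-methoxycyclobut-2-en-1-one (second equivalent of 15), CCOC1=CC(=O)C1OC
Why: Proposed new method: the closest known reaction type is the Danheiser benzannulation of cyclobutenones with alkoxy- and siloxyalkynes, extended here to a terminal aryl ethynyl ether and run twice on one substrate, one molecule of 15 being consumed per alkyne. Compound 15 should open by thermal 4π-electrocyclic ring opening to vinylketene 16, whose ketene C=C bond adds [2+2] to the ynol ether; the resulting 3-aryloxy-4-vinylcyclobutenone opens again (4π) to a dienylketene, which closes by 6π-electrocyclisation and tautomerises to the phenol. Each of rings C and D is thus closed by a 6π-electrocyclic closure, and the net new ring bonds are C1–C6 and C2–C3 (the alkyne carbons to the former vinylic α-carbon and carbonyl carbon of 15). No stereocentre is created, and the one stereocentre of racemic 15 becomes sp2. The selectivity needed is the regiochemistry of the ketene [2+2] step: the unsubstituted alkyne carbon, made nucleophilic by the oxygen lone pair, must bond to the ketene carbonyl carbon, which places the new hydroxyl meta to the aryl ether oxygen with OMe on C4 and OEt on C5. This polarisation should be secured in 11 because both ynol ether oxygens are flanked by two ortho substituents, so the O–C(sp) bond is twisted out of the plane of ring B and the lone pair is donated to the alkyne and not to the arene. The excess of 15 drives the second annulation, and the methanolysis returns any product phenol that has been acylated by 16.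

Step 8
Reactants: 17 5,5'-{[2,4-dimethoxy-6-(2,4,6-trimethoxyphenoxy)-1,3-phenylene]bis(oxy)}bis(3-ethoxy-2-methoxyphenol)
Product: 18 5,5'-{[2,4-dihydroxy-6-(2,4,6-trihydroxyphenoxy)-1,3-phenylene]bis(oxy)}bis(benzene-1,2,3-triol)
Conditions: BBr3 (20 equiv), CH2Cl2, −78 °C → rt, Ar; then H2O, 0 °C; isolation under Ar
Reagents that add atoms: none
Why: Lewis-acid dealkylation of aryl alkyl ethers; BBr3 coordinates each ether oxygen and bromide removes the methyl or ethyl group by SN2, while the diaryl ether bonds offer no sp3 carbon and should survive, and the acidic, non-oxidising medium suits the air-sensitive undecaphenol.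

## Compound list

1 | 4-fluoro-2,6-dimethoxybenzaldehyde | COc1cc(F)cc(OC)c1C=O | starting material
2 | 4-fluoro-2,6-dimethoxybenzene-1,3-dicarbaldehyde | COc1cc(F)c(C=O)c(OC)c1C=O | intermediate
3 | 2,4,6-trimethoxyphenol | COc1cc(OC)c(O)c(OC)c1 | starting material
4 | 2,6-dimethoxy-4-(2,4,6-trimethoxyphenoxy)benzene-1,3-dicarbaldehyde | COc1cc(OC)c(Oc2cc(OC)c(C=O)c(OC)c2C=O)c(OC)c1 | intermediate
5 | 2,6-dimethoxy-4-(2,4,6-trimethoxyphenoxy)-1,3-phenylene diformate | COc1cc(OC)c(Oc2cc(OC)c(OC=O)c(OC)c2OC=O)c(OC)c1 | intermediate
6 | 2,6-dimethoxy-4-(2,4,6-trimethoxyphenoxy)benzene-1,3-diol | COc1cc(OC)c(Oc2cc(OC)c(O)c(OC)c2O)c(OC)c1 | intermediate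
7 | trichloroethylene | ClC=C(Cl)Cl | starting material
8 | dichloroacetylene (dichloroethyne) | ClC#CCl | intermediate
9 | 1,3-bis{[(E)-1,2-dichloroethenyl]oxy}-2,6-dimethoxy-4-(2,4,6-trimethoxyphenoxy)benzene | COc1cc(OC)c(Oc2cc(OC)c(O/C(Cl)=C\Cl)c(OC)c2O/C(Cl)=C\Cl)c(OC)c1 | intermediate
10 | dilithium bis(acetylide) of 11: 1,3-bis[(lithioethynyl)oxy]-2,6-dimethoxy-4-(2,4,6-trimethoxyphenoxy)benzene | COc1cc(OC)c(Oc2cc(OC)c(OC#C[Li])c(OC)c2OC#C[Li])c(OC)c1 | intermediate
11 | 1,3-bis(ethynyloxy)-2,6-dimethoxy-4-(2,4,6-trimethoxyphenoxy)benzene | COc1cc(OC)c(Oc2cc(OC)c(OC#C)c(OC)c2OC#C)c(OC)c1 | intermediate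
12 | methoxyacetyl chloride | COCC(=O)Cl | starting material
13 | ethoxyacetylene (ethoxyethyne) | CCOC#C | starting material
14 | methoxyketene | COC=C=O | intermediate
15 | racemic 3-ethoxy-4-methoxycyclobut-2-en-1-one | CCOC1=CC(=O)C1OC | intermediate
16 | (3Z)-3-ethoxy-4-methoxybuta-1,3-dien-1-one (vinylketene, methoxy turned outward) | O=C=C/C(OCC)=C/OC | intermediate
17 | 5,5'-{[2,4-dimethoxy-6-(2,4,6-trimethoxyphenoxy)-1,3-phenylene]bis(oxy)}bis(3-ethoxy-2-methoxyphenol) | COc1cc(OC)c(Oc2cc(OC)c(Oc3cc(O)c(OC)c(OCC)c3)c(OC)c2Oc2cc(O)c(OC)c(OCC)c2)c(OC)c1 | intermediate
18 | 5,5'-{[2,4-dihydroxy-6-(2,4,6-trihydroxyphenoxy)-1,3-phenylene]bis(oxy)}bis(benzene-1,2,3-triol) | Oc1cc(O)c(Oc2cc(O)c(Oc3cc(O)c(O)c(O)c3)c(O)c2Oc2cc(O)c(O)c(O)c2)c(O)c1 | target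

## Step count and least certain steps

Total step count: 8. Longest linear sequence: 7 steps (1 → 2 → 4 → 6 → 9 → 11 → 17 → 18; step 6 is a one-step side branch).

**Step 7 (key step, proposed new method).**
- Risk: thermal oligomerisation of the terminal aryl ethynyl ethers may outrun their capture by the vinylketene. The second annulation may also stall after the first, because the phenol formed first consumes vinylketene by O-acylation.
- Fallback: known chemistry, setting out from bisphenol 6 and returning at target 18; it gives up the ring construction and makes the B4–O and B6–O bonds by SNAr on an unhindered fluoride. Twofold SNAr of 6 with two equivalents of the starting aldehyde 1 (Cs2CO3, DMSO, 100 °C; fluoride para to the formyl group) would give 4,4'-{[2,4-dimethoxy-6-(2,4,6-trimethoxyphenoxy)-1,3-phenylene]bis(oxy)}bis(2,6-dimethoxybenzaldehyde) F1. Baeyer–Villiger oxidation with mCPBA would give 4,4'-{[2,4-dimethoxy-6-(2,4,6-trimethoxyphenoxy)-1,3-phenylene]bis(oxy)}bis(2,6-dimethoxyphenyl) diformate F2, and catalytic K2CO3 in methanol would convert it into 4,4'-{[2,4-dimethoxy-6-(2,4,6-trimethoxyphenoxy)-1,3-phenylene]bis(oxy)}bis(2,6-dimethoxyphenol) F3. BBr3 would then cleave the nine methyl ethers to 18.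

**Step 5.**
- Risk: oligomerisation or hydration of the terminal ynol ethers during work-up and isolation, and ring lithiation by the small excess of butyllithium.
- Fallback: from 9 (through 10) back to 11. The acetylide 10 is quenched with Me3SiCl instead of water to give 1,3-bis{[(trimethylsilyl)ethynyl]oxy}-2,6-dimethoxy-4-(2,4,6-trimethoxyphenoxy)benzene F4, which can be purified and stored. Catalytic K2CO3 in methanol at 0 °C removes the silyl groups immediately before step 7, and the solution of 11 is carried on after solvent exchange without isolation.

**Step 6.**
- Risk: self-condensation of the alkoxyketene faster than its cycloaddition, and hydrolysis of the vinylogous ester during purification.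
- Fallback: since 15 is made directly from starting materials, there is no numbered intermediate to branch from. The fallback replaces 12 and 13 by commercial diethyl squarate F5 and returns at 15. Reduction of one carbonyl with LiAlH(Ot-Bu)3 (THF, −78 °C) would give racemic 2,3-diethoxy-4-hydroxycyclobut-2-en-1-one F6. Acid-induced rearrangement with loss of ethanol would give 3-ethoxycyclobut-3-ene-1,2-dione F7. A second hydride reduction at the carbonyl next to the ethoxy-bearing carbon (the one that is not part of the vinylogous ester) would give racemic 3-ethoxy-4-hydroxycyclobut-2-en-1-one F8. O-Methylation with MeI and Ag2O would give 15.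

**Step 8.**
- Risk: incomplete cleavage of the nine ethers, giving mixtures of partly alkylated phenols, and air oxidation of the undecaphenol during isolation.
- Fallback: from 17 back to 18 by derivatise–purify–release. The crude dealkylation product is acetylated directly (Ac2O, pyridine) to the undecaacetate of 18 F9, which is stable and can be chromatographed; under-dealkylated material is separated at this stage and resubmitted. Acid-catalysed methanolysis (HCl generated from AcCl in MeOH, Ar) then releases 18 without base.

**Step 1.**
- Risk: sluggish substitution of the aldehyde-deactivated ring, and Lewis-acid-induced loss of the methyl group from the methoxy that ends up between two carbonyl groups.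
- Fallback: from 1 back to 2 with the ring carbon as nucleophile instead of electrophile. Compound 1 is converted into its dimethyl acetal, 2-(dimethoxymethyl)-5-fluoro-1,3-dimethoxybenzene F10 (HC(OMe)3, cat. TsOH, MeOH). Directed ortho-lithiation between fluorine and methoxy (n-BuLi, THF, −78 °C) would give [3-(dimethoxymethyl)-6-fluoro-2,4-dimethoxyphenyl]lithium F11. A DMF quench at −78 °C and aqueous HCl work-up, which also cleaves the acetal, would give 2.

## Further compounds

F1 | step 7 | 4,4'-{[2,4-dimethoxy-6-(2,4,6-trimethoxyphenoxy)-1,3-phenylene]bis(oxy)}bis(2,6-dimethoxybenzaldehyde) | COc1cc(OC)c(Oc2cc(OC)c(Oc3cc(OC)c(C=O)c(OC)c3)c(OC)c2Oc2cc(OC)c(C=O)c(OC)c2)c(OC)c1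
F2 | step 7 | 4,4'-{[2,4-dimethoxy-6-(2,4,6-trimethoxyphenoxy)-1,3-phenylene]bis(oxy)}bis(2,6-dimethoxyphenyl) diformate | COc1cc(OC)c(Oc2cc(OC)c(Oc3cc(OC)c(OC=O)c(OC)c3)c(OC)c2Oc2cc(OC)c(OC=O)c(OC)c2)c(OC)c1
F3 | step 7 | 4,4'-{[2,4-dimethoxy-6-(2,4,6-trimethoxyphenoxy)-1,3-phenylene]bis(oxy)}bis(2,6-dimethoxyphenol) | COc1cc(OC)c(Oc2cc(OC)c(Oc3cc(OC)c(O)c(OC)c3)c(OC)c2Oc2cc(OC)c(O)c(OC)c2)c(OC)c1
F4 | step 5 | 1,3-bis{[(trimethylsilyl)ethynyl]oxy}-2,6-dimethoxy-4-(2,4,6-trimethoxyphenoxy)benzene | COc1cc(OC)c(Oc2cc(OC)c(OC#C[Si](C)(C)C)c(OC)c2OC#C[Si](C)(C)C)c(OC)c1
F5 | step 6 | diethyl squarate (3,4-diethoxycyclobut-3-ene-1,2-dione) | CCOC1=C(OCC)C(=O)C1=O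
F6 | step 6 | racemic 2,3-diethoxy-4-hydroxycyclobut-2-en-1-one | CCOC1=C(OCC)C(=O)C1O
F7 | step 6 | 3-ethoxycyclobut-3-ene-1,2-dione | CCOC1=CC(=O)C1=O
F8 | step 6 | racemic 3-ethoxy-4-hydroxycyclobut-2-en-1-one | CCOC1=CC(=O)C1O
F9 | step 8 | undecaacetate of 18 (all eleven hydroxyls as acetates) | CC(=O)Oc1cc(OC(C)=O)c(Oc2cc(OC(C)=O)c(Oc3cc(OC(C)=O)c(OC(C)=O)c(OC(C)=O)c3)c(OC(C)=O)c2Oc2cc(OC(C)=O)c(OC(C)=O)c(OC(C)=O)c2)c(OC(C)=O)c1
F10 | step 1 | 2-(dimethoxymethyl)-5-fluoro-1,3-dimethoxybenzene | COc1cc(F)cc(OC)c1C(OC)OC
F11 | step 1 | [3-(dimethoxymethyl)-6-fluoro-2,4-dimethoxyphenyl]lithium | COc1cc(F)c([Li])c(OC)c1C(OC)OC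
A1 | alternative 1 | dimethyl 5-[3,5-dimethoxy-2,4-bis(3,4,5-trimethoxyphenoxy)phenoxy]-2,4,6-trihydroxyisophthalate | COC(=O)c1c(O)c(C(=O)OC)c(O)c(Oc2cc(OC)c(Oc3cc(OC)c(OC)c(OC)c3)c(OC)c2Oc2cc(OC)c(OC)c(OC)c2)c1O
A2 | alternative 1 | dimethyl 3-oxoglutarate | COC(=O)CC(=O)CC(=O)OC
A3 | alternative 1 | dimethyl 2-[3,5-dimethoxy-2,4-bis(3,4,5-trimethoxyphenoxy)phenoxy]malonate | COC(=O)C(Oc1cc(OC)c(Oc2cc(OC)c(OC)c(OC)c2)c(OC)c1Oc1cc(OC)c(OC)c(OC)c1)C(=O)OC
A4 | alternative 2 | 2,4-bis(3,4,5-trimethoxyphenoxy)-5-(2,4,6-trimethoxyphenoxy)isophthalaldehyde | COc1cc(OC)c(Oc2cc(C=O)c(Oc3cc(OC)c(OC)c(OC)c3)c(C=O)c2Oc2cc(OC)c(OC)c(OC)c2)c(OC)c1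
A5 | alternative 2 | 2,4-difluoro-5-(2,4,6-trimethoxyphenoxy)isophthalaldehyde | COc1cc(OC)c(Oc2cc(C=O)c(F)c(C=O)c2F)c(OC)c1
A6 | alternative 2 | 3,4,5-trimethoxyphenol | COc1cc(O)cc(OC)c1OC
A7 | alternative 3 | 2,4-bis(3,4,5-trimethoxyphenoxy)-5-(2,4,6-trimethoxyphenoxy)benzene-1,3-diol | COc1cc(OC)c(Oc2cc(O)c(Oc3cc(OC)c(OC)c(OC)c3)c(O)c2Oc2cc(OC)c(OC)c(OC)c2)c(OC)c1
A8 | alternative 3 | 1,3-bis(3,4,5-trimethoxyphenoxy)propan-2-one | COc1cc(OCC(=O)COc2cc(OC)c(OC)c(OC)c2)cc(OC)c1OC
A9 | alternative 3 | methyl 3-(2,4,6-trimethoxyphenoxy)propiolate | COC(=O)C#COc1c(OC)cc(OC)cc1OC
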